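**Plan**

1. Retrosynthesis: the five phenols are unmasked last (one aryl triflate, four MOM ethers). The dihydrofuran ring (ring B) is then cut at O1–C7a and C3–C3a in one stroke, giving a 3-(methoxymethoxy)-5-(arylethyl)benzyne and a (2R,3R)-trans-stilbene oxide. Each partner is cut at its ArCH=CHAr bond (HWE).
2. Enabling feature: O1 and C3 sit on the neighbouring ring-A carbons C7a and C3a, C4–O flanks C3a, and O1–C2–C3 is a masked oxirane. A 3-alkoxybenzyne can therefore insert into the C3–O bond of the epoxide: oxygen adds at C7a (remote from C4–O) and the carbanion at C3a closes onto C3.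
3. Helpers: a triflate on the 4-oxygen of the C2 aryl ring steers C–O cleavage to C3 and is hydrolysed at the end. The TMS/OTf pair that releases the aryne is put on ring A by carbamate-directed ortho-lithiation between its two oxygens.
4. Forward order: two HWE olefinations; one stilbene is epoxidised (Shi), the other hydrogenated and converted into the ortho-silylaryl triflate. The aryne/epoxide annulation builds ring B onto ring A; MOM removal and triflate hydrolysis follow.
5. Stereochemistry: C2 comes from the Shi epoxidation (its C–O bond is never broken). C3 is set in the key step, trans to the C2 aryl group, giving (2S,3S).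

Key step: step 12

Convention: dihydrobenzofuran numbering of the target is used throughout (O1, C2, C3, C3a, C4 to C7, C7a); ring A is the benzo ring, ring B the dihydrofuran ring; MOM = methoxymethyl.

**Route**

Step 1
Reactants: 1 3,5-dihydroxybenzaldehyde
Product: 2 3,5-bis(methoxymethoxy)benzaldehyde
Conditions: MOMCl (2.6 equiv), i-Pr2NEt (3 equiv), CH2Cl2, 0 °C to rt
Reagents that add atoms: chloromethyl methyl ether (MOMCl), COCCl
Why: O-alkylation of both phenols by the reactive α-chloro ether under amine base (MOM protection) leaves the formyl group untouched.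

Step 2
Reactants: 3 diethyl (4-hydroxybenzyl)phosphonate
Product: 4 diethyl {[4-(trifluoromethanesulfonyloxy)phenyl]methyl}phosphonate
Conditions: PhNTf2, Et3N, DMAP (cat.), CH2Cl2, rt
Reagents that add atoms: N-phenylbis(trifluoromethanesulfonimide) (PhNTf2), O=S(=O)(N(c1ccccc1)S(=O)(=O)C(F)(F)F)C(F)(F)F
Why: chemoselective O-triflation of the phenol by the mild triflyl donor installs the electron-withdrawing mask that later controls the epoxide opening.

Step 3
Reactants: 2 3,5-bis(methoxymethoxy)benzaldehyde; 4 diethyl {[4-(trifluoromethanesulfonyloxy)phenyl]methyl}phosphonate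
Product: 5 4-[(E)-2-[3,5-bis(methoxymethoxy)phenyl]ethenyl]phenyl trifluoromethanesulfonate
Conditions: NaH, THF, 0 °C to rt (base added to the mixture of 2 and 4)
Reagents that add atoms: none
Why: Horner–Wadsworth–Emmons olefination of a benzylphosphonate anion with a non-enolisable aryl aldehyde should give the E-stilbene through the reversible addition/anti-elimination manifold, and the aryl triflate tolerates the brief exposure to the stabilised carbanion at 0 °C.

Step 4
Reactants: 5 4-[(E)-2-[3,5-bis(methoxymethoxy)phenyl]ethenyl]phenyl trifluoromethanesulfonate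
Product: 6 4-[(2R,3R)-3-[3,5-bis(methoxymethoxy)phenyl]oxiran-2-yl]phenyl trifluoromethanesulfonate (trans epoxide)
Conditions: D-fructose-derived ketone catalyst (1,2:4,5-di-O-isopropylidene-β-D-erythro-hexo-2,3-diulo-2,6-pyranose, 30 mol %), KHSO5 (as 2KHSO5·KHSO4·K2SO4), K2CO3, Bu4NHSO4, MeCN–dimethoxymethane/aq. Na2B4O7 buffer (pH about 10.5), 0 °C
Reagents that add atoms: potassium peroxymonosulfate, [K+].[O-]S(=O)(=O)OO
Why: Shi epoxidation, in which the chiral dioxirane formed in situ transfers oxygen through a spiro transition state; with this ketone E-stilbenes are expected to give the (R,R)-epoxide, the alkene geometry is retained (trans), and the absence of a para-donor on either ring makes the epoxide stable to isolation.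

Step 5
Reactants: 1 3,5-dihydroxybenzaldehyde
Product: 7 3-hydroxy-5-(methoxymethoxy)benzaldehyde
Conditions: MOMCl (1.0 equiv), i-Pr2NEt (1.1 equiv), DMF, 0 °C; chromatography, recovered 1 recycled
Reagents that add atoms: chloromethyl methyl ether (MOMCl), COCCl
Why: statistical mono-O-alkylation of the symmetric resorcinol with one equivalent of the chloro ether; the bis-ether formed beside 7 is compound 2 and is added to the stock for step 3.

Step 6
Reactants: 3 diethyl (4-hydroxybenzyl)phosphonate
Product: 8 diethyl {[4-(methoxymethoxy)phenyl]methyl}phosphonate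
Conditions: MOMCl, i-Pr2NEt, CH2Cl2, 0 °C to rt
Reagents that add atoms: chloromethyl methyl ether (MOMCl), COCCl
Why: MOM protection of the phenol by O-alkylation; the phosphonate ester is inert.

Step 7
Reactants: 7 3-hydroxy-5-(methoxymethoxy)benzaldehyde; 8 diethyl {[4-(methoxymethoxy)phenyl]methyl}phosphonate
Product: 9 3-(methoxymethoxy)-5-[(E)-2-[4-(methoxymethoxy)phenyl]ethenyl]phenol
Conditions: KOtBu (2.5 equiv), DMF, 0 °C to rt; aq. NH4Cl
Reagents that add atoms: none
Why: Horner–Wadsworth–Emmons olefination run on the phenoxide of 7, whose meta-oxido group is not conjugated with the formyl group and so leaves it electrophilic; the alkene geometry is irrelevant because the double bond is reduced next.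

Step 8
Reactants: 9 3-(methoxymethoxy)-5-[(E)-2-[4-(methoxymethoxy)phenyl]ethenyl]phenol
Product: 10 3-(methoxymethoxy)-5-{2-[4-(methoxymethoxy)phenyl]ethyl}phenol
Conditions: H2 (1 atm), Pd/C, EtOAc, rt
Reagents that add atoms: none
Why: heterogeneous catalytic hydrogenation of the stilbene double bond; aryl MOM ethers and the phenol are not touched.

Step 9
Reactants: 10 3-(methoxymethoxy)-5-{2-[4-(methoxymethoxy)phenyl]ethyl}phenol
Product: 11 3-(methoxymethoxy)-5-{2-[4-(methoxymethoxy)phenyl]ethyl}phenyl N-(propan-2-yl)carbamate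
Conditions: i-PrNCO, Et3N (cat.), CH2Cl2, rt
Reagents that add atoms: isopropyl isocyanate, CC(C)N=C=O
Why: base-catalysed addition of the phenol to the isocyanate gives an N-isopropyl carbamate, a directing group for ortho-lithiation that can later be removed under mild E1cB conditions.

Step 10
Reactants: 11 3-(methoxymethoxy)-5-{2-[4-(methoxymethoxy)phenyl]ethyl}phenyl N-(propan-2-yl)carbamate
Product: 15 3-(methoxymethoxy)-5-{2-[4-(methoxymethoxy)phenyl]ethyl}-2-(trimethylsilyl)phenyl N-(propan-2-yl)carbamate, via N-silyl carbamate 12 (not isolated), via aryllithium 13 (not isolated), via bis-silyl carbamate 14 (not isolated)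
Conditions: TBSOTf (1.05 equiv), TMEDA, Et2O, 0 °C to rt; n-BuLi (2.2 equiv), TMEDA, −78 °C; TMSCl, −78 °C to rt; aq. NaHSO4 work-up
Reagents that add atoms: chlorotrimethylsilane, C[Si](C)(C)Cl
Why: directed ortho-metalation: after N-silylation in the flask, the carbamate and the OMOM group jointly direct n-BuLi to the C–H between the two oxygens (the future C3a), TMSCl silylates the aryllithium, and the N–Si bond is hydrolysed on acidic work-up.

Step 11
Reactants: 15 3-(methoxymethoxy)-5-{2-[4-(methoxymethoxy)phenyl]ethyl}-2-(trimethylsilyl)phenyl N-(propan-2-yl)carbamate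
Product: 17 3-(methoxymethoxy)-5-{2-[4-(methoxymethoxy)phenyl]ethyl}-2-(trimethylsilyl)phenyl trifluoromethanesulfonate, via silylphenol 16 (not isolated)
Conditions: DBU, Et2NH, MeCN, 40 °C; then PhNTf2, rt
Reagents that add atoms: N-phenylbis(trifluoromethanesulfonimide) (PhNTf2), O=S(=O)(N(c1ccccc1)S(=O)(=O)C(F)(F)F)C(F)(F)F
Why: E1cB cleavage of the N–H carbamate releases the phenoxide (the isocyanate is scavenged by Et2NH as a urea), which is triflated in the same flask to give the ortho-silylaryl triflate aryne precursor.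

Step 12
Reactants: 17 3-(methoxymethoxy)-5-{2-[4-(methoxymethoxy)phenyl]ethyl}-2-(trimethylsilyl)phenyl trifluoromethanesulfonate; 6 4-[(2R,3R)-3-[3,5-bis(methoxymethoxy)phenyl]oxiran-2-yl]phenyl trifluoromethanesulfonate
Product: 20 4-[(2S,3S)-3-[3,5-bis(methoxymethoxy)phenyl]-4-(methoxymethoxy)-6-{2-[4-(methoxymethoxy)phenyl]ethyl}-2,3-dihydro-1-benzofuran-2-yl]phenyl trifluoromethanesulfonate, via aryne 18 (not isolated), via oxiranium zwitterion 19 (not isolated)
Conditions: CsF (3 equiv), MeCN, rt; 17 (1.5 equiv) added slowly to 6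
Reagents that add atoms: none
Why: Proposed new method: fluoride attack on silicon of 17 expels triflate to give aryne 18, whose triple bond (future C7a≡C3a) is polarised by the inductively withdrawing OMOM group on the neighbouring carbon (future C4), so the oxirane oxygen of 6 should add to the remote, more electrophilic terminus (C7a) while the aryl carbanion of zwitterion 19 develops at C3a next to the C–O bond that stabilises it. In the O-aryl oxiranium ion of 19 the C–O bond at the carbon bearing the 3,5-bis(methoxymethoxy)phenyl group should ionise in preference to the one at the triflyloxyphenyl-substituted carbon, because the strongly electron-withdrawing para-triflyloxy group destabilises positive charge at its benzylic carbon far more than two meta-alkoxy groups do at the other, and the C3a carbanion then collapses onto that carbon to form C3–C3a; overall the aryne is inserted into one C–O σ-bond of the epoxide, the closest known reaction type being the fluoride-triggered insertion of arynes into the C–O bond of a monosubstituted aryl epoxide to give a 3-aryl-2,3-dihydrobenzofuran, extended here to an enantiopure unsymmetrical trans-1,2-diaryl epoxide. Ring B closes as a five-membered ring by intramolecular anion–cation recombination, that is, expansion of the oxiranium ring by the two aryne carbons; since the departing oxygen lies inside the new ring an in-line SN2 displacement is excluded and the closure is ion-pair (front-side) in character. C2 keeps the configuration of the epoxide carbon because its C–O bond is never broken ((R) in 6 becomes (S) in 20 only through the change in CIP priorities), and C3 is set trans to the C2 aryl group both by front-side collapse of the tight ion pair (retention) and by the steric preference of the planar benzylic cation, the two pathways converging on (2S,3S). The step needs regioselectivity on the aryne (secured by the C4 OMOM group), regioselectivity of C–O cleavage (secured by the triflate mask on the C2 aryl ring) and suppression of fluoride or solvent capture of 19 (sparingly soluble CsF, slow addition of 17, fast intramolecular collapse).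

Step 13
Reactants: 20 4-[(2S,3S)-3-[3,5-bis(methoxymethoxy)phenyl]-4-(methoxymethoxy)-6-{2-[4-(methoxymethoxy)phenyl]ethyl}-2,3-dihydro-1-benzofuran-2-yl]phenyl trifluoromethanesulfonate
Product: 21 4-[(2S,3S)-3-(3,5-dihydroxyphenyl)-4-hydroxy-6-[2-(4-hydroxyphenyl)ethyl]-2,3-dihydro-1-benzofuran-2-yl]phenyl trifluoromethanesulfonate
Conditions: HCl (conc., cat.), MeOH–THF, 40 °C
Reagents that add atoms: none
Why: acid-catalysed acetal exchange removes the four aryl MOM ethers, and the triflate still on the C2 aryl ring keeps the benzylic C2–O bond from ionising under acid, so C2 and C3 are not disturbed.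

Step 14
Reactants: 21 4-[(2S,3S)-3-(3,5-dihydroxyphenyl)-4-hydroxy-6-[2-(4-hydroxyphenyl)ethyl]-2,3-dihydro-1-benzofuran-2-yl]phenyl trifluoromethanesulfonate
Product: 22 5-[(2S,3S)-4-hydroxy-2-(4-hydroxyphenyl)-6-[2-(4-hydroxyphenyl)ethyl]-2,3-dihydro-1-benzofuran-3-yl]benzene-1,3-diol (CNP0315602.1)
Conditions: Et4NOH (aq., excess), 1,4-dioxane, rt, under Ar; aq. NH4Cl
Reagents that add atoms: none
Why: hydroxide attacks sulfur of the aryl triflate (S–O cleavage) and frees the last phenol at room temperature, conditions under which the C3–H and the trans ring fusion should be stable.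

**Compound list**

1 | 3,5-dihydroxybenzaldehyde | O=Cc1cc(O)cc(O)c1 | starting material
2 | 3,5-bis(methoxymethoxy)benzaldehyde | O=Cc1cc(OCOC)cc(OCOC)c1 | intermediate
3 | diethyl (4-hydroxybenzyl)phosphonate | CCOP(=O)(Cc1ccc(O)cc1)OCC | starting material
4 | diethyl {[4-(trifluoromethanesulfonyloxy)phenyl]methyl}phosphonate | CCOP(=O)(Cc1ccc(OS(=O)(=O)C(F)(F)F)cc1)OCC | intermediate
5 | 4-[(E)-2-[3,5-bis(methoxymethoxy)phenyl]ethenyl]phenyl trifluoromethanesulfonate | COCOc1cc(/C=C/c2ccc(OS(=O)(=O)C(F)(F)F)cc2)cc(OCOC)c1 | intermediate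
6 | 4-[(2R,3R)-3-[3,5-bis(methoxymethoxy)phenyl]oxiran-2-yl]phenyl trifluoromethanesulfonate (trans) | FC(F)(F)S(=O)(=O)Oc1ccc(cc1)[C@H]1O[C@@H]1c1cc(OCOC)cc(OCOC)c1 | intermediate
7 | 3-hydroxy-5-(methoxymethoxy)benzaldehyde | O=Cc1cc(O)cc(OCOC)c1 | intermediate
8 | diethyl {[4-(methoxymethoxy)phenyl]methyl}phosphonate | CCOP(=O)(Cc1ccc(OCOC)cc1)OCC | intermediate
9 | 3-(methoxymethoxy)-5-[(E)-2-[4-(methoxymethoxy)phenyl]ethenyl]phenol | COCOc1ccc(/C=C/c2cc(O)cc(OCOC)c2)cc1 | intermediate
10 | 3-(methoxymethoxy)-5-{2-[4-(methoxymethoxy)phenyl]ethyl}phenol | COCOc1ccc(CCc2cc(O)cc(OCOC)c2)cc1 | intermediate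
11 | 3-(methoxymethoxy)-5-{2-[4-(methoxymethoxy)phenyl]ethyl}phenyl N-(propan-2-yl)carbamate | COCOc1ccc(CCc2cc(OCOC)cc(OC(=O)NC(C)C)c2)cc1 | intermediate
12 | N-[tert-butyl(dimethyl)silyl] derivative of carbamate 11 | COCOc1ccc(CCc2cc(OCOC)cc(OC(=O)N(C(C)C)[Si](C)(C)C(C)(C)C)c2)cc1 | intermediate
13 | 2-lithio derivative of 12 (lithium on the ring carbon between the OMOM and carbamate oxygens) | COCOc1ccc(CCc2cc(OCOC)c([Li])c(OC(=O)N(C(C)C)[Si](C)(C)C(C)(C)C)c2)cc1 | intermediate
14 | 2-(trimethylsilyl) derivative of 12 (N-silyl and C-silyl) | COCOc1ccc(CCc2cc(OCOC)c([Si](C)(C)C)c(OC(=O)N(C(C)C)[Si](C)(C)C(C)(C)C)c2)cc1 | intermediate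
15 | 3-(methoxymethoxy)-5-{2-[4-(methoxymethoxy)phenyl]ethyl}-2-(trimethylsilyl)phenyl N-(propan-2-yl)carbamate | COCOc1ccc(CCc2cc(OCOC)c([Si](C)(C)C)c(OC(=O)NC(C)C)c2)cc1 | intermediate
16 | 3-(methoxymethoxy)-5-{2-[4-(methoxymethoxy)phenyl]ethyl}-2-(trimethylsilyl)phenol | COCOc1ccc(CCc2cc(OCOC)c([Si](C)(C)C)c(O)c2)cc1 | intermediate
17 | 3-(methoxymethoxy)-5-{2-[4-(methoxymethoxy)phenyl]ethyl}-2-(trimethylsilyl)phenyl trifluoromethanesulfonate | COCOc1ccc(CCc2cc(OCOC)c([Si](C)(C)C)c(OS(=O)(=O)C(F)(F)F)c2)cc1 | intermediate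
18 | 3-(methoxymethoxy)-5-{2-[4-(methoxymethoxy)phenyl]ethyl}benzyne (1,2-didehydrobenzene, triple bond C1≡C2) | COCOC1=CC(CCc2ccc(OCOC)cc2)=CC#C1 | intermediate
19 | zwitterion from O-addition of 6 to C1 of 18: O-aryl (2R,3R)-diaryloxiranium ion with the aryl carbanion at C2 of the former aryne | COCOC1=CC(CCc2ccc(OCOC)cc2)=CC([O+]2[C@H](c3ccc(OS(=O)(=O)C(F)(F)F)cc3)[C@H]2c2cc(OCOC)cc(OCOC)c2)=[C-]1 | intermediate
20 | 4-[(2S,3S)-3-[3,5-bis(methoxymethoxy)phenyl]-4-(methoxymethoxy)-6-{2-[4-(methoxymethoxy)phenyl]ethyl}-2,3-dihydro-1-benzofuran-2-yl]phenyl trifluoromethanesulfonate (trans) | COCOc1ccc(CCc2cc(OCOC)c3c(c2)O[C@H](c2ccc(OS(=O)(=O)C(F)(F)F)cc2)[C@H]3c2cc(OCOC)cc(OCOC)c2)cc1 | intermediate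
21 | 4-[(2S,3S)-3-(3,5-dihydroxyphenyl)-4-hydroxy-6-[2-(4-hydroxyphenyl)ethyl]-2,3-dihydro-1-benzofuran-2-yl]phenyl trifluoromethanesulfonate | Oc1ccc(CCc2cc(O)c3c(c2)O[C@H](c2ccc(OS(=O)(=O)C(F)(F)F)cc2)[C@H]3c2cc(O)cc(O)c2)cc1 | intermediate
22 | 5-[(2S,3S)-4-hydroxy-2-(4-hydroxyphenyl)-6-[2-(4-hydroxyphenyl)ethyl]-2,3-dihydro-1-benzofuran-3-yl]benzene-1,3-diol | Oc1ccc(CCc2cc(O)c3c(c2)O[C@H](c2ccc(O)cc2)[C@H]3c2cc(O)cc(O)c2)cc1 | target

**Step count and risks**

Total step count: 14. Longest linear sequence: 9 steps (steps 5, 7, 8, 9, 10, 11, 12, 13, 14) from 3,5-dihydroxybenzaldehyde.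

Steps most likely to fail:

1. Step 12. The oxiranium ion may cleave at the wrong C–O bond, the zwitterion may be intercepted by fluoride or solvent before the carbanion closes, or the benzylic cation may rearrange by hydride shift. The fallback uses known chemistry, forming C3–C3a and then O1–C2 in separate steps with double inversion. It sets out from 10 and 5 and comes back at 21.
   - 10 is capped (MOMCl, i-Pr2NEt) as 1,3-bis(methoxymethoxy)-5-{2-[4-(methoxymethoxy)phenyl]ethyl}benzene F1.
   - n-BuLi (THF, 0 °C) lithiates F1 between its two OMOM groups to give [2,6-bis(methoxymethoxy)-4-{2-[4-(methoxymethoxy)phenyl]ethyl}phenyl]lithium F2.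
   - 5 is epoxidised as in step 4, but with the enantiomeric (L-sorbose-derived) ketone catalyst, to give 4-[(2S,3S)-3-[3,5-bis(methoxymethoxy)phenyl]oxiran-2-yl]phenyl trifluoromethanesulfonate F3.
   - F2 opens F3 (BF3·OEt2, THF, −78 °C) in an SN2-type aryl–epoxide opening, with inversion at the carbon bearing the bis(methoxymethoxy)phenyl group, to give 4-[(1R,2S)-2-[3,5-bis(methoxymethoxy)phenyl]-2-[2,6-bis(methoxymethoxy)-4-{2-[4-(methoxymethoxy)phenyl]ethyl}phenyl]-1-hydroxyethyl]phenyl trifluoromethanesulfonate F4.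
   - HCl/MeOH removes the five MOM groups to give 4-[(1R,2S)-2-(3,5-dihydroxyphenyl)-2-{2,6-dihydroxy-4-[2-(4-hydroxyphenyl)ethyl]phenyl}-1-hydroxyethyl]phenyl trifluoromethanesulfonate F5.
   - Mitsunobu cyclodehydration (PPh3, DIAD, THF, 0 °C) closes ring B through either of the two equivalent ortho-phenols with inversion at the carbinol carbon. The double inversion from the (S,S)-epoxide should give trans-(2S,3S) 21, from which step 14 follows.

2. Step 10. The silyl triflate may transfer to a MOM acetal oxygen (loss of a MOM group), lithiation may occur away from the position between the two oxygens, or the carbamoyl group may migrate (anionic Fries). The fallback avoids the silyl triflate. It sets out from 10 and comes back at 16.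
   - Carbamoylation (ClC(=O)NEt2, NaH, THF) gives 3-(methoxymethoxy)-5-{2-[4-(methoxymethoxy)phenyl]ethyl}phenyl N,N-diethylcarbamate F6.
   - Directed ortho-lithiation with in situ silylation (s-BuLi, TMEDA, TMSCl, THF, −78 °C) gives 3-(methoxymethoxy)-5-{2-[4-(methoxymethoxy)phenyl]ethyl}-2-(trimethylsilyl)phenyl N,N-diethylcarbamate F7.
   - Reductive cleavage of the tertiary carbamate with Cp2Zr(H)Cl (THF, rt) gives silylphenol 16, here isolated, which is triflated (PhNTf2, DBU, MeCN) to 17 as in the second half of step 11.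

3. Step 14. The polyphenolate may oxidise in air, or ring B may open through a para-quinone methide once the C2 aryl phenoxide is unmasked under base. The fallback reverses the order of the two unmasking steps so that the basic S–O cleavage runs on a substrate without free phenols. It sets out from 20 and comes back at 22.
   - Et4NOH (aq.), 1,4-dioxane, rt gives 4-[(2S,3S)-3-[3,5-bis(methoxymethoxy)phenyl]-4-(methoxymethoxy)-6-{2-[4-(methoxymethoxy)phenyl]ethyl}-2,3-dihydro-1-benzofuran-2-yl]phenol F8.
   - The four MOM ethers of F8 are then removed with HCl (cat.) in MeOH at rt to give 22.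

Further compounds
F1 | step 12 | 1,3-bis(methoxymethoxy)-5-{2-[4-(methoxymethoxy)phenyl]ethyl}benzene | COCOc1ccc(CCc2cc(OCOC)cc(OCOC)c2)cc1
F2 | step 12 | [2,6-bis(methoxymethoxy)-4-{2-[4-(methoxymethoxy)phenyl]ethyl}phenyl]lithium | COCOc1ccc(CCc2cc(OCOC)c([Li])c(OCOC)c2)cc1
F3 | step 12 | 4-[(2S,3S)-3-[3,5-bis(methoxymethoxy)phenyl]oxiran-2-yl]phenyl trifluoromethanesulfonate | FC(F)(F)S(=O)(=O)Oc1ccc(cc1)[C@@H]1O[C@H]1c1cc(OCOC)cc(OCOC)c1
F4 | step 12 | 4-[(1R,2S)-2-[3,5-bis(methoxymethoxy)phenyl]-2-[2,6-bis(methoxymethoxy)-4-{2-[4-(methoxymethoxy)phenyl]ethyl}phenyl]-1-hydroxyethyl]phenyl trifluoromethanesulfonate | FC(F)(F)S(=O)(=O)Oc1ccc(cc1)[C@H](O)[C@H](c1c(OCOC)cc(CCc2ccc(OCOC)cc2)cc1OCOC)c1cc(OCOC)cc(OCOC)c1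
F5 | step 12 | 4-[(1R,2S)-2-(3,5-dihydroxyphenyl)-2-{2,6-dihydroxy-4-[2-(4-hydroxyphenyl)ethyl]phenyl}-1-hydroxyethyl]phenyl trifluoromethanesulfonate | FC(F)(F)S(=O)(=O)Oc1ccc(cc1)[C@H](O)[C@H](c1c(O)cc(CCc2ccc(O)cc2)cc1O)c1cc(O)cc(O)c1
F6 | step 10 | 3-(methoxymethoxy)-5-{2-[4-(methoxymethoxy)phenyl]ethyl}phenyl N,N-diethylcarbamate | COCOc1ccc(CCc2cc(OCOC)cc(OC(=O)N(CC)CC)c2)cc1
F7 | step 10 | 3-(methoxymethoxy)-5-{2-[4-(methoxymethoxy)phenyl]ethyl}-2-(trimethylsilyl)phenyl N,N-diethylcarbamate | COCOc1ccc(CCc2cc(OCOC)c([Si](C)(C)C)c(OC(=O)N(CC)CC)c2)cc1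
F8 | step 14 | 4-[(2S,3S)-3-[3,5-bis(methoxymethoxy)phenyl]-4-(methoxymethoxy)-6-{2-[4-(methoxymethoxy)phenyl]ethyl}-2,3-dihydro-1-benzofuran-2-yl]phenol | COCOc1ccc(CCc2cc(OCOC)c3c(c2)O[C@H](c2ccc(O)cc2)[C@H]3c2cc(OCOC)cc(OCOC)c2)cc1
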